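**Reagent count.** In a closed flask of constant volume running the suspected steps, the reagent charged stays equal to free reagent plus target plus second product, so reagent held as second product is missing from the other two. You want the target after 4.0 h as the charge of second substrate rises.

| flask | starting material | reagent | second substrate | remark | time |
|---|---|---|---|---|---|
| grey | 23 mM | 1.2 equiv | 0.12 equiv | run made earlier |  |
| cedar | 34 mM | 1.20 equiv | 0.120 equiv |  | 4.0 h |
| oak | 34 mM | 1.20 equiv | 0.250 equiv |  | 4.0 h |
| maple | 34 mM | 1.20 equiv | 0.500 equiv |  | 4.0 h |
| larch | 34 mM | 1.20 equiv | 1.00 equiv |  | 4.0 h |
| elm | 34 mM | 1.20 equiv | 2.00 equiv |  | 4.0 h |

grey run (percent of the starting material charged)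

| time / h | target / % | starting material / % |
|---|---|---|
| 0.500 | 16.4 | 79.6 |
| 1.00 | 24.2 | 70.3 |
| 1.33 | 26.5 | 66.1 |
| 2.00 | 28.6 | 61.7 |
| 2.50 | 29.3 | 59.4 |

(scatter of a reading: 0.3 percentage points)

- percentages count the starting material that a species holds: one self-condensation product counts as two
- on the list of suspects stand: second substrate + reagent <-> second product; starting material + reagent <-> target; 2 starting material -> self-condensation product
- "hardly changes" means that all values lie within two and a half points (for a concentration: within two and a half percent of the largest)

- amount of target at the end, in percent of the starting material charged for cedar, oak, maple, larch, elm, in this order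
- how that number moves from the first to the last of them (falls, then rises / rises, then falls / hardly changes / falls all the way / rises all the way)

**Main step.** Begin with starting material and reagent forming target, and nothing else. Grey's target rose by only 0.7 percentage points between its last two readings, so I freeze the ratio there. Its last reading, with free reagent taken as charge minus target, gives 0.0236 mM⁻¹. This reading, with the scatter of grey's readings on it, is the frozen equilibrium quotient, target over starting material times free reagent, a mass-action ratio. It reads low if second product had already formed. Multiplied by cedar's charge it becomes 0.804, and with the count above my reckoning for cedar gives 39.3% target.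

**Self-condensation.** Grey's unaccounted starting material grew by 1.6 points over that last interval. At equal share of starting material remaining, a second-order loss in percent per hour scales with the charge. Holding cedar at grey's share for 4.0 h therefore removes about 18.9% of the starting material, a coarse figure from two readings. The quotient then gives 33.3% for cedar.

**Second substrate.** If cedar's whole second substrate captured reagent, the same reckoning gives 31.0%, so I place cedar between these two figures. Grey gives me no quotient for this capture. I therefore set no number for elm, whose second substrate charge is larger than its reagent charge, and I commit to a falling row.

**The forecast.** It gives 33%, 30%, 25%, 14% and 2%, a row that falls all the way. For elm it says “reagent is nearly gone and target has drained back”. So it sets a number for elm where I set none.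

**The result.** The flasks give 34.2%, 33.4%, 31.9%, 29.2% and 24.8%, a row that falls all the way.

    second substrate + reagent ⇌ second product (K = 15.0 M⁻¹, k = 0.650 M⁻¹ min⁻¹)
    starting material + reagent ⇌ target (K = 25.0 M⁻¹, k = 0.300 M⁻¹ min⁻¹)
    2 starting material → self-condensation product (k = 0.0330 M⁻¹ min⁻¹)

**Frozen quotient.** Fed cedar's 47.1% starting material and 68.5% reagent of its own charge, the quotient gives 31.1% target against 34.2%. Fed elm's 52.5% and 44.0%, it gives 22.3% against 24.8%. Elm's second product stood at 14.4 mM after 2.00 h and at 14.4 mM after 4.00 h, with target at 25.4% and 24.8%. Over those hours elm's self-condensation product rose from 14.2% to 22.7%, while its starting material fell from 60.3% to 52.5%.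

The readings come from a simulation for substances that don't exist, and the scatter is random.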